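(The data are simulated from invented constants.)

- Whatever you charge stays in a closed flask, so the amounts at any moment add up to the charge. This mass balance frames the whole reckoning.

| flask | starting material | remark | time |
|---|---|---|---|
| maple | 0.028 M | run made earlier |  |
| ash | 0.044 M | run made earlier |  |
| east | 0.020 M |  | 2.0 h |
| south | 0.020 M |  | 3.0 h |

- maple (time / h: target / %, side product A / %): 0.417: 12.7, 18.2; 1.33: 15.1, 17.1; 2.50: 15.8, 17.8; 4.00: 15.2, 17.9
- ash (time / h: target / %, side product A / %): 0.250: 9.1, 15.3; 0.667: 15.1, 17.7; 1.50: 15.2, 18.5; 4.00: 15.1, 18.0

(each reading ± 0.5 percentage points)

- which one finishes higher in share of target in all that became target or side product A or side product B ("neither" within 2 percentage points) (east / south / neither)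
- share of target in all that became target or side product A or side product B, east
- share of target in all that became target or side product A or side product B, south



- Start with the ash run. Target reads 9.1% at 0.250 h. Continued as a straight line, that start meets the level of 15.1% at 0.415 h, which is its knee.
- Side product A starts steeper in ash, at 15.3%. Its knee comes earlier, at 0.294 h.
- The two curves do not cross in ash, where target ends lower than side product A.
- Target plus side product A ends at 33.1% in maple and 33.1% in ash. You carry this held sum to the new flasks.
- Suppose the knee stretches inversely with the charge. At 0.020 M, target's knee then falls at 0.913 h, earlier than east's 2.0 h. So I expect both flasks to be at their levels.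
- The share asked for is then target over the held sum plus side product B, which nobody read.
- With no side product B, my share is 45.9%. If the whole remainder of 66.9% were side product B, it is 15.2%.
- If side product B simply accumulates, south, read later, carries at least east's amount. I therefore commit to that range, with east not lower.
- The forecast picks values inside my range, near its low end: 15.3% for east, 15.3% for south, and neither as the answer. Its words are “East and south should therefore match”.
- The flask gives 35.7% for east and 30.6% for south, so east finishes higher.

    starting material → side product A (k = 5.21 × 10⁻⁴ s⁻¹)
    starting material → intermediate A (k = 0.00195 s⁻¹)
    intermediate A → intermediate C (k = 4.07 × 10⁻⁵ s⁻¹)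
    intermediate B → target (k = 0.00155 s⁻¹)
    intermediate C → side product B (k = 3.38 × 10⁻⁴ s⁻¹)
    starting material → intermediate B (k = 4.55 × 10⁻⁴ s⁻¹)

- At 2.00 h, east holds 10.2% of side product B. The read target level over the held sum plus that amount gives 35.1%, against the flask's 35.7%.
- South holds 17.4% at 3.00 h, which gives 30.1%, against 30.6%.
- Intermediate A holds 50.4% in east and 43.5% in south at those times.
- Now read the east flask at 8.0 h. It holds 42.8% of side product B, so the same reckoning gives 20.0%, and the flask gives 20.4%.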